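**Retrosynthetic overview**
- Rings and locants: the upper dihydrobenzofuran is ring C (benzo) fused to ring D (furan), with ring A on C2 and ring B on C3. The lower one is ring G (benzo) fused to ring F (furan), with ring C on C2, ring E on C3, OH on C4 and the styryl arm (ring H) on C6. Each is numbered O1, C2, C3, C3a, C4–C7, C7a.
- Disconnections: the styryl arm comes off last (Heck reaction at C6 of ring G). Each dihydrofuran is cut at C2–O1 (enantioselective O–H insertion of an aryl diazoacetate into a phenol, sets C2) and at C3–C3a (Friedel–Crafts closure of the C3 benzylic cation, sets C3 trans to C2).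
- Ring order: ring F is closed first, onto a symmetric phloroglucinol bis-ether that becomes ring G. Then the 4-triflate of ring C is cleaved and the same three-step annulation closes ring D. The arm and the deprotections follow.
- Enabling feature: C3a of the F/G unit is the ring G carbon that lies between both ring G oxygens (O1 and the C4 oxygen) and para to C6. With C6 carried as oxygen, ring G is a phloroglucinol whose two carbons ortho to O1 are equivalent and activated by three oxygens. C3 is benzylic to ring E, and its neighbour C2 already holds the configuration.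
- Polarity control: the 2,4-dioxygenated rings (A, C, H) travel as aryl sulfonates, so C2 cannot ionise and no aryl shift competes with ring closure. The 3,5-dioxygenated rings (B, E) travel as benzyl ethers.

Key step: step 8

Remark: compounds 1, 5, 8 and 25 and all unnumbered reagents are taken as commercial. Ts = 4-methylbenzenesulfonyl, Tf = trifluoromethanesulfonyl, Bn = benzyl.

**Step 1**
Reactants: 1 methyl 2-(2,4-dihydroxyphenyl)acetate
Product: 2 methyl 2-[2-hydroxy-4-(triflyloxy)phenyl]acetate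
Conditions: PhNTf2 (1.0 equiv), Et3N, CH2Cl2, 0 °C
Reagents that add atoms: N-phenylbis(trifluoromethanesulfonimide), O=S(=O)(N(c1ccccc1)S(=O)(=O)C(F)(F)F)C(F)(F)F
Why: selective O-sulfonylation of a phenol: the bulky triflimide should take the unhindered 4-hydroxyl rather than the 2-hydroxyl that is flanked by the acetate arm, which installs the one sulfonate that is cleaved alone in step 9.

**Step 2**
Reactants: 2 methyl 2-[2-hydroxy-4-(triflyloxy)phenyl]acetate
Product: 3 methyl 2-[2-(tosyloxy)-4-(triflyloxy)phenyl]acetate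
Conditions: TsCl, Et3N, DMAP (cat.), CH2Cl2, 0 °C to rt
Reagents that add atoms: p-toluenesulfonyl chloride, Cc1ccc(cc1)S(=O)(=O)Cl
Why: O-tosylation of the remaining phenol makes both ring oxygens electron-withdrawing, and the tosylate is the one that survives the later hydroxide cleavage of the triflate.

**Step 3**
Reactants: 3 methyl 2-[2-(tosyloxy)-4-(triflyloxy)phenyl]acetate
Product: 4 methyl 2-diazo-2-[2-(tosyloxy)-4-(triflyloxy)phenyl]acetate
Conditions: 4-acetamidobenzenesulfonyl azide, DBU, MeCN, 0 °C to rt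
Reagents that add atoms: 4-acetamidobenzenesulfonyl azide, CC(=O)Nc1ccc(cc1)S(=O)(=O)N=[N+]=[N-]
Why: Regitz diazo transfer to the benzylic methylene of an aryl acetate, made more acidic by the sulfonyloxy groups, gives the donor/acceptor diazo ester.

**Step 4**
Reactants: 5 phloroglucinol
Product: 6 3,5-bis(allyloxy)phenol
Conditions: allyl bromide (2.0 equiv), K2CO3, acetone, reflux
Reagents that add atoms: allyl bromide, C=CCBr
Why: twofold Williamson etherification of a triol with three equivalent hydroxyls (statistical, the bis-ether is separated from mono- and tris-ether) leaves a phenol whose two ortho carbons are equivalent.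

**Step 5**
Reactants: 4 methyl 2-diazo-2-[2-(tosyloxy)-4-(triflyloxy)phenyl]acetate; 6 3,5-bis(allyloxy)phenol
Product: 7 methyl (2S)-2-[3,5-bis(allyloxy)phenoxy]-2-[2-(tosyloxy)-4-(triflyloxy)phenyl]acetate
Conditions: Pd(PhCN)2Cl2 (5 mol %), chiral spiro-bis(oxazoline) ligand on a 1,1'-spirobiindane backbone (6 mol %, the enantiomer that gives the (S)-ester), Na[B(3,5-(CF3)2C6H3)4] (12 mol %), 5 Å molecular sieves, CHCl3, 30 °C
Reagents that add atoms: none
Why: enantioselective insertion of an α-aryl-α-diazoacetate into a phenol O–H bond under a chiral spiro-bis(oxazoline) complex of divalent palladium, in which the ligand decides the configuration of the new centre (the later C2 of ring F, (S) in this ester) and O–H insertion should outpace reaction at the allyl alkenes.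

**Step 6**
Reactants: 8 1-bromo-3,5-bis(benzyloxy)benzene
Product: 9 [3,5-bis(benzyloxy)phenyl]magnesium bromide, kept as a THF solution under argon and titrated before each use
Conditions: Mg turnings, BrCH2CH2Br (cat.), THF, rt to 40 °C
Reagents that add atoms: magnesium, [Mg]
Why: insertion of magnesium into the aryl C–Br bond (Grignard reagent formation) leaves the benzyl ethers untouched, and one batch of the solution supplies the aryl additions of steps 7 and 13.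

**Step 7**
Reactants: 7 methyl (2S)-2-[3,5-bis(allyloxy)phenoxy]-2-[2-(tosyloxy)-4-(triflyloxy)phenyl]acetate; 9 [3,5-bis(benzyloxy)phenyl]magnesium bromide
Product: 11 (1RS,2S)-2-[3,5-bis(allyloxy)phenoxy]-1-[3,5-bis(benzyloxy)phenyl]-2-[2-(tosyloxy)-4-(triflyloxy)phenyl]ethan-1-ol (both C1 epimers), via aldehyde 10 (not isolated)
Conditions: 7, i-Bu2AlH (1.1 equiv), CH2Cl2, −78 °C; then 9 (3 equiv, THF solution), −78 to −30 °C; aq. KNaC4H4O6
Reagents that add atoms: none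
Why: reduction of the ester at −78 °C stops at the aluminium hemiacetal of aldehyde 10, which aryl Grignard 9 intercepts in the same flask (one-pot reduction/Grignard addition), so the enolisable α-centre is never exposed to base as a free aldehyde; the new carbinol centre need not be controlled because step 8 ionises it.

**Step 8**
Reactants: 11 (1RS,2S)-2-[3,5-bis(allyloxy)phenoxy]-1-[3,5-bis(benzyloxy)phenyl]-2-[2-(tosyloxy)-4-(triflyloxy)phenyl]ethan-1-ol
Product: 13 (2R,3R)-4,6-bis(allyloxy)-3-[3,5-bis(benzyloxy)phenyl]-2-[2-(tosyloxy)-4-(triflyloxy)phenyl]-2,3-dihydrobenzofuran, via benzylic cation 12 (not isolated)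
Conditions: Bi(OTf)3 (10 mol %), CH2Cl2–(CF3)2CHOH 4:1, 0.01 M, 0 °C to rt
Reagents that add atoms: none
Why: Bi(OTf)3 in the ionising, non-nucleophilic fluorinated alcohol removes the hydroxyl of either carbinol epimer and gives benzylic cation 12, which a ring G carbon ortho to the ether oxygen captures, and loss of the proton restores the arene (intramolecular Friedel–Crafts cycloalkylation, the reaction type by which β-aryloxy benzylic alcohols and α-aryloxy ketones are closed to dihydrobenzofurans and benzofurans). Ring F closes through bond C3–C3a in a five-membered closure that is endo with respect to the C7a=C3a π bond of the arene, which the strongly electrophilic, poorly stabilised cation allows. The new stereocentre C3 is set by the existing C2: in the transition state the C2–O bond lies over the cation plane and ring C on C2 turns away from ring E (allylic 1,2-strain), so ring G adds to the face that gives the trans (2R,3R) product, and both carbinol epimers converge. Site selectivity needs no control because the two ortho carbons of the 3,5-bis(allyloxy)phenoxy ring are equivalent and each is activated by three oxygens. The step needs a C3 cation that does not lose the C2–O bond, is not bridged by ring C and does not lose the C2 proton: the tosylate and triflate make ring C a poor donor, so C2 cannot ionise and ring C cannot migrate, and the very nucleophilic ring G should outrun proton loss at high dilution.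

**Step 9**
Reactants: 13 (2R,3R)-4,6-bis(allyloxy)-3-[3,5-bis(benzyloxy)phenyl]-2-[2-(tosyloxy)-4-(triflyloxy)phenyl]-2,3-dihydrobenzofuran
Product: 14 (2R,3R)-4,6-bis(allyloxy)-3-[3,5-bis(benzyloxy)phenyl]-2-[4-hydroxy-2-(tosyloxy)phenyl]-2,3-dihydrobenzofuran
Conditions: Et4NOH (20% aq., 2.5 equiv), 1,4-dioxane, rt, 15 min; then 1 M HCl
Reagents that add atoms: none
Why: hydroxide attacks sulfur of the aryl triflate far faster than sulfur of the hindered aryl tosylate (S–O cleavage of aryl triflates by Et4NOH), which frees only the hydroxyl para to C2 of ring F and turns ring C from spectator into the nucleophile of the second annulation.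

**Step 10**
Reactants: 1 methyl 2-(2,4-dihydroxyphenyl)acetate
Product: 15 methyl 2-[2,4-bis(tosyloxy)phenyl]acetate
Conditions: TsCl (2.3 equiv), Et3N, DMAP (cat.), CH2Cl2, 0 °C to rt
Reagents that add atoms: p-toluenesulfonyl chloride, Cc1ccc(cc1)S(=O)(=O)Cl
Why: exhaustive O-tosylation gives the electron-poor form of ring A.

**Step 11**
Reactants: 15 methyl 2-[2,4-bis(tosyloxy)phenyl]acetate
Product: 16 methyl 2-diazo-2-[2,4-bis(tosyloxy)phenyl]acetate
Conditions: 4-acetamidobenzenesulfonyl azide, DBU, MeCN, 0 °C to rt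
Reagents that add atoms: 4-acetamidobenzenesulfonyl azide, CC(=O)Nc1ccc(cc1)S(=O)(=O)N=[N+]=[N-]
Why: Regitz diazo transfer as in step 3.

**Step 12**
Reactants: 14 (2R,3R)-4,6-bis(allyloxy)-3-[3,5-bis(benzyloxy)phenyl]-2-[4-hydroxy-2-(tosyloxy)phenyl]-2,3-dihydrobenzofuran; 16 methyl 2-diazo-2-[2,4-bis(tosyloxy)phenyl]acetate
Product: 17 methyl (2S)-2-{4-[(2R,3R)-4,6-bis(allyloxy)-3-[3,5-bis(benzyloxy)phenyl]-2,3-dihydrobenzofuran-2-yl]-3-(tosyloxy)phenoxy}-2-[2,4-bis(tosyloxy)phenyl]acetate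
Conditions: Pd(PhCN)2Cl2 (5 mol %), the same spiro-bis(oxazoline) ligand enantiomer (6 mol %), Na[B(3,5-(CF3)2C6H3)4] (12 mol %), 5 Å molecular sieves, CHCl3, 30 °C
Reagents that add atoms: none
Why: the same catalyst-controlled O–H insertion as in step 5 joins the ring A unit to the only free phenol, O4 of ring C, and the ligand sets the new centre (the later C2 of ring D, (S) in this ester) independently of the remote ring F centres.

**Step 13**
Reactants: 17 methyl (2S)-2-{4-[(2R,3R)-4,6-bis(allyloxy)-3-[3,5-bis(benzyloxy)phenyl]-2,3-dihydrobenzofuran-2-yl]-3-(tosyloxy)phenoxy}-2-[2,4-bis(tosyloxy)phenyl]acetate; 9 [3,5-bis(benzyloxy)phenyl]magnesium bromide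
Product: 19 (1RS,2S)-2-{4-[(2R,3R)-4,6-bis(allyloxy)-3-[3,5-bis(benzyloxy)phenyl]-2,3-dihydrobenzofuran-2-yl]-3-(tosyloxy)phenoxy}-1-[3,5-bis(benzyloxy)phenyl]-2-[2,4-bis(tosyloxy)phenyl]ethan-1-ol (both C1 epimers), via aldehyde 18 (not isolated)
Conditions: 17, i-Bu2AlH (1.1 equiv), CH2Cl2, −78 °C; then 9 (3 equiv, THF solution), −78 to −30 °C; aq. KNaC4H4O6
Reagents that add atoms: none
Why: one-pot reduction/Grignard addition as in step 7 through the aluminium hemiacetal of aldehyde 18, again without any need to control the carbinol centre.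

**Step 14**
Reactants: 19 (1RS,2S)-2-{4-[(2R,3R)-4,6-bis(allyloxy)-3-[3,5-bis(benzyloxy)phenyl]-2,3-dihydrobenzofuran-2-yl]-3-(tosyloxy)phenoxy}-1-[3,5-bis(benzyloxy)phenyl]-2-[2,4-bis(tosyloxy)phenyl]ethan-1-ol
Product: 21 (2R,3R)-5-[(2R,3R)-4,6-bis(allyloxy)-3-[3,5-bis(benzyloxy)phenyl]-2,3-dihydrobenzofuran-2-yl]-3-[3,5-bis(benzyloxy)phenyl]-2-[2,4-bis(tosyloxy)phenyl]-6-(tosyloxy)-2,3-dihydrobenzofuran, via benzylic cation 20 (not isolated)
Conditions: Bi(OTf)3 (10 mol %), CH3NO2–CH2Cl2 1:1, 0.005 M, 0 °C to rt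
Reagents that add atoms: none
Why: Friedel–Crafts cycloalkylation as in step 8: cation 20 is attacked by C5 of ring C, the carbon ortho to the ether oxygen and para to the tosyloxy group (the other ortho carbon, C3, is crowded by the tosylate), ring B takes the face trans to ring A for the same conformational reason, and the tosylates on ring A prevent ionisation at C2 and aryl migration; CH3NO2 replaces the fluorinated alcohol so that the benzylic C2–O bond of ring F stays closed.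

**Step 15**
Reactants: 21 (the doubly annulated bis-allyl ether)
Product: 22 (2R,3R)-5-[(2R,3R)-3-[3,5-bis(benzyloxy)phenyl]-4,6-dihydroxy-2,3-dihydrobenzofuran-2-yl]-3-[3,5-bis(benzyloxy)phenyl]-2-[2,4-bis(tosyloxy)phenyl]-6-(tosyloxy)-2,3-dihydrobenzofuran
Conditions: Pd(PPh3)4 (5 mol %), morpholine (6 equiv), THF, rt
Reagents that add atoms: none
Why: zerovalent palladium ionises the two aryl allyl ethers and morpholine captures the allyl groups (Tsuji–Trost deallylation), which leaves tosylates, benzyl ethers and both dihydrofurans untouched.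

**Step 16**
Reactants: 22 (the ring G diol)
Product: 23 (2R,3R)-5-[(2R,3R)-3-[3,5-bis(benzyloxy)phenyl]-4,6-bis(triflyloxy)-2,3-dihydrobenzofuran-2-yl]-3-[3,5-bis(benzyloxy)phenyl]-2-[2,4-bis(tosyloxy)phenyl]-6-(tosyloxy)-2,3-dihydrobenzofuran
Conditions: Tf2O (2.5 equiv), pyridine, CH2Cl2, 0 °C
Reagents that add atoms: trifluoromethanesulfonic anhydride, O=S(=O)(OS(=O)(=O)C(F)(F)F)C(F)(F)F
Why: O-triflation of both ring G phenols: the unhindered C6 triflate becomes the coupling handle and the C4 triflate, shielded by the substituent on C3, serves as protection that step 21 removes.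

**Step 17**
Reactants: 23 (the ring G bis-triflate)
Product: 24 (2R,3R)-3-(3,5-dihydroxyphenyl)-5-[(2R,3R)-3-(3,5-dihydroxyphenyl)-4,6-bis(triflyloxy)-2,3-dihydrobenzofuran-2-yl]-2-[2,4-bis(tosyloxy)phenyl]-6-(tosyloxy)-2,3-dihydrobenzofuran
Conditions: H2 (1 atm), Pd/C (10 wt %), EtOAc–MeOH, rt
Reagents that add atoms: none
Why: hydrogenolysis of the four benzyl ethers is done before the alkene exists; aryl sulfonates are inert under neutral conditions, and the ring benzylic C2–O bonds, deactivated by the sulfonyloxy-substituted aryl groups, should be cleaved much more slowly than O-benzyl groups.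

**Step 18**
Reactants: 25 2,4-dihydroxybenzaldehyde
Product: 26 2,4-bis(tosyloxy)benzaldehyde
Conditions: TsCl (2.3 equiv), Et3N, DMAP (cat.), CH2Cl2, 0 °C to rt
Reagents that add atoms: p-toluenesulfonyl chloride, Cc1ccc(cc1)S(=O)(=O)Cl
Why: exhaustive O-tosylation puts ring H into its electron-poor, base-labile protected form.

**Step 19**
Reactants: 26 2,4-bis(tosyloxy)benzaldehyde
Product: 27 2,4-bis(tosyloxy)styrene
Conditions: Ph3PCH3Br, KOtBu, THF, 0 °C; then 26, −78 to 0 °C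
Reagents that add atoms: methyltriphenylphosphonium bromide, C[P+](c1ccccc1)(c1ccccc1)c1ccccc1.[Br-]
Why: Wittig methylenation of the aldehyde with the non-stabilised ylide, which aryl tosylates tolerate at low temperature.

**Step 20**
Reactants: 24 (the tetraphenol bis-triflate); 27 2,4-bis(tosyloxy)styrene
Product: 28 (2R,3R)-5-[(2R,3R)-6-[(E)-2-[2,4-bis(tosyloxy)phenyl]ethenyl]-3-(3,5-dihydroxyphenyl)-4-(triflyloxy)-2,3-dihydrobenzofuran-2-yl]-3-(3,5-dihydroxyphenyl)-2-[2,4-bis(tosyloxy)phenyl]-6-(tosyloxy)-2,3-dihydrobenzofuran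
Conditions: Pd(OAc)2 (10 mol %), P(o-tol)3 (20 mol %), LiCl, Et3N, DMF, 90 °C
Reagents that add atoms: none
Why: Mizoroki–Heck reaction: oxidative addition should occur at the unhindered C6 triflate and not at the C4 triflate next to the substituted C3a–C3 junction, and syn insertion into the electron-poor styrene followed by syn β-hydride elimination gives the (E)-stilbene; free phenols are tolerated.

**Step 21**
Reactants: 28 (the protected stilbene)
Product: 29 target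
Conditions: KOH (excess), MeOH–THF–H2O, 60 °C, argon; then 1 M HCl
Reagents that add atoms: none
Why: hydroxide cleaves the five aryl tosylates (two on ring A, one on ring C, two on ring H) and the remaining aryl triflate at sulfur (S–O cleavage), which frees the last six phenols without touching any stereocentre; should a C2–O bond open reversibly to a quinone methide under base, re-closure returns the favoured trans ring.

**Compound list**
1 | methyl 2-(2,4-dihydroxyphenyl)acetate | COC(=O)Cc1ccc(O)cc1O | starting material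
2 | methyl 2-[2-hydroxy-4-(triflyloxy)phenyl]acetate | COC(=O)Cc1ccc(OS(=O)(=O)C(F)(F)F)cc1O | intermediate
3 | methyl 2-[2-(tosyloxy)-4-(triflyloxy)phenyl]acetate | COC(=O)Cc1ccc(OS(=O)(=O)C(F)(F)F)cc1OS(=O)(=O)c1ccc(C)cc1 | intermediate
4 | methyl 2-diazo-2-[2-(tosyloxy)-4-(triflyloxy)phenyl]acetate | COC(=O)C(=[N+]=[N-])c1ccc(OS(=O)(=O)C(F)(F)F)cc1OS(=O)(=O)c1ccc(C)cc1 | intermediate
5 | phloroglucinol | Oc1cc(O)cc(O)c1 | starting material
6 | 3,5-bis(allyloxy)phenol | Oc1cc(OCC=C)cc(OCC=C)c1 | intermediate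
7 | methyl (2S)-2-[3,5-bis(allyloxy)phenoxy]-2-[2-(tosyloxy)-4-(triflyloxy)phenyl]acetate | COC(=O)[C@@H](Oc1cc(OCC=C)cc(OCC=C)c1)c1ccc(OS(=O)(=O)C(F)(F)F)cc1OS(=O)(=O)c1ccc(C)cc1 | intermediate
8 | 1-bromo-3,5-bis(benzyloxy)benzene | Brc1cc(OCc2ccccc2)cc(OCc2ccccc2)c1 | starting material
9 | [3,5-bis(benzyloxy)phenyl]magnesium bromide, kept as a titrated THF solution | Br[Mg]c1cc(OCc2ccccc2)cc(OCc2ccccc2)c1 | intermediate
10 | (2S)-2-[3,5-bis(allyloxy)phenoxy]-2-[2-(tosyloxy)-4-(triflyloxy)phenyl]acetaldehyde, held as its aluminium hemiacetal | O=C[C@@H](Oc1cc(OCC=C)cc(OCC=C)c1)c1ccc(OS(=O)(=O)C(F)(F)F)cc1OS(=O)(=O)c1ccc(C)cc1 | intermediate (not isolated)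
11 | (1RS,2S)-2-[3,5-bis(allyloxy)phenoxy]-1-[3,5-bis(benzyloxy)phenyl]-2-[2-(tosyloxy)-4-(triflyloxy)phenyl]ethan-1-ol | OC(c1cc(OCc2ccccc2)cc(OCc2ccccc2)c1)[C@@H](Oc1cc(OCC=C)cc(OCC=C)c1)c1ccc(OS(=O)(=O)C(F)(F)F)cc1OS(=O)(=O)c1ccc(C)cc1 | intermediate
12 | benzylic cation at C1 of 11 | [CH+](c1cc(OCc2ccccc2)cc(OCc2ccccc2)c1)[C@@H](Oc1cc(OCC=C)cc(OCC=C)c1)c1ccc(OS(=O)(=O)C(F)(F)F)cc1OS(=O)(=O)c1ccc(C)cc1 | intermediate (not isolated)
13 | (2R,3R)-4,6-bis(allyloxy)-3-[3,5-bis(benzyloxy)phenyl]-2-[2-(tosyloxy)-4-(triflyloxy)phenyl]-2,3-dihydrobenzofuran | Cc1ccc(cc1)S(=O)(=O)Oc1cc(OS(=O)(=O)C(F)(F)F)ccc1[C@@H]1Oc2cc(OCC=C)cc(OCC=C)c2[C@H]1c1cc(OCc2ccccc2)cc(OCc2ccccc2)c1 | intermediate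
14 | (2R,3R)-4,6-bis(allyloxy)-3-[3,5-bis(benzyloxy)phenyl]-2-[4-hydroxy-2-(tosyloxy)phenyl]-2,3-dihydrobenzofuran | Cc1ccc(cc1)S(=O)(=O)Oc1cc(O)ccc1[C@@H]1Oc2cc(OCC=C)cc(OCC=C)c2[C@H]1c1cc(OCc2ccccc2)cc(OCc2ccccc2)c1 | intermediate
15 | methyl 2-[2,4-bis(tosyloxy)phenyl]acetate | COC(=O)Cc1ccc(OS(=O)(=O)c2ccc(C)cc2)cc1OS(=O)(=O)c1ccc(C)cc1 | intermediate
16 | methyl 2-diazo-2-[2,4-bis(tosyloxy)phenyl]acetate | COC(=O)C(=[N+]=[N-])c1ccc(OS(=O)(=O)c2ccc(C)cc2)cc1OS(=O)(=O)c1ccc(C)cc1 | intermediate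
17 | methyl (2S)-2-{4-[(2R,3R)-4,6-bis(allyloxy)-3-[3,5-bis(benzyloxy)phenyl]-2,3-dihydrobenzofuran-2-yl]-3-(tosyloxy)phenoxy}-2-[2,4-bis(tosyloxy)phenyl]acetate | COC(=O)[C@@H](Oc1ccc([C@@H]2Oc3cc(OCC=C)cc(OCC=C)c3[C@H]2c2cc(OCc3ccccc3)cc(OCc3ccccc3)c2)c(OS(=O)(=O)c2ccc(C)cc2)c1)c1ccc(OS(=O)(=O)c2ccc(C)cc2)cc1OS(=O)(=O)c1ccc(C)cc1 | intermediate
18 | aldehyde from 17 (CHO in place of CO2Me, (2S)), held as its aluminium hemiacetal | O=C[C@@H](Oc1ccc([C@@H]2Oc3cc(OCC=C)cc(OCC=C)c3[C@H]2c2cc(OCc3ccccc3)cc(OCc3ccccc3)c2)c(OS(=O)(=O)c2ccc(C)cc2)c1)c1ccc(OS(=O)(=O)c2ccc(C)cc2)cc1OS(=O)(=O)c1ccc(C)cc1 | intermediate (not isolated)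
19 | (1RS,2S)-2-{4-[(2R,3R)-4,6-bis(allyloxy)-3-[3,5-bis(benzyloxy)phenyl]-2,3-dihydrobenzofuran-2-yl]-3-(tosyloxy)phenoxy}-1-[3,5-bis(benzyloxy)phenyl]-2-[2,4-bis(tosyloxy)phenyl]ethan-1-ol | OC(c1cc(OCc2ccccc2)cc(OCc2ccccc2)c1)[C@@H](Oc1ccc([C@@H]2Oc3cc(OCC=C)cc(OCC=C)c3[C@H]2c2cc(OCc3ccccc3)cc(OCc3ccccc3)c2)c(OS(=O)(=O)c2ccc(C)cc2)c1)c1ccc(OS(=O)(=O)c2ccc(C)cc2)cc1OS(=O)(=O)c1ccc(C)cc1 | intermediate
20 | benzylic cation at C1 of 19 | [CH+](c1cc(OCc2ccccc2)cc(OCc2ccccc2)c1)[C@@H](Oc1ccc([C@@H]2Oc3cc(OCC=C)cc(OCC=C)c3[C@H]2c2cc(OCc3ccccc3)cc(OCc3ccccc3)c2)c(OS(=O)(=O)c2ccc(C)cc2)c1)c1ccc(OS(=O)(=O)c2ccc(C)cc2)cc1OS(=O)(=O)c1ccc(C)cc1 | intermediate (not isolated)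
21 | (2R,3R)-5-[(2R,3R)-4,6-bis(allyloxy)-3-[3,5-bis(benzyloxy)phenyl]-2,3-dihydrobenzofuran-2-yl]-3-[3,5-bis(benzyloxy)phenyl]-2-[2,4-bis(tosyloxy)phenyl]-6-(tosyloxy)-2,3-dihydrobenzofuran | c1ccccc1COc1cc(OCc2ccccc2)cc(c1)[C@@H]1c2cc([C@@H]3Oc4cc(OCC=C)cc(OCC=C)c4[C@H]3c3cc(OCc4ccccc4)cc(OCc4ccccc4)c3)c(OS(=O)(=O)c3ccc(C)cc3)cc2O[C@H]1c1ccc(OS(=O)(=O)c2ccc(C)cc2)cc1OS(=O)(=O)c1ccc(C)cc1 | intermediate
22 | (2R,3R)-5-[(2R,3R)-3-[3,5-bis(benzyloxy)phenyl]-4,6-dihydroxy-2,3-dihydrobenzofuran-2-yl]-3-[3,5-bis(benzyloxy)phenyl]-2-[2,4-bis(tosyloxy)phenyl]-6-(tosyloxy)-2,3-dihydrobenzofuran | c1ccccc1COc1cc(OCc2ccccc2)cc(c1)[C@@H]1c2cc([C@@H]3Oc4cc(O)cc(O)c4[C@H]3c3cc(OCc4ccccc4)cc(OCc4ccccc4)c3)c(OS(=O)(=O)c3ccc(C)cc3)cc2O[C@H]1c1ccc(OS(=O)(=O)c2ccc(C)cc2)cc1OS(=O)(=O)c1ccc(C)cc1 | intermediate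
23 | (2R,3R)-5-[(2R,3R)-3-[3,5-bis(benzyloxy)phenyl]-4,6-bis(triflyloxy)-2,3-dihydrobenzofuran-2-yl]-3-[3,5-bis(benzyloxy)phenyl]-2-[2,4-bis(tosyloxy)phenyl]-6-(tosyloxy)-2,3-dihydrobenzofuran | c1ccccc1COc1cc(OCc2ccccc2)cc(c1)[C@@H]1c2cc([C@@H]3Oc4cc(OS(=O)(=O)C(F)(F)F)cc(OS(=O)(=O)C(F)(F)F)c4[C@H]3c3cc(OCc4ccccc4)cc(OCc4ccccc4)c3)c(OS(=O)(=O)c3ccc(C)cc3)cc2O[C@H]1c1ccc(OS(=O)(=O)c2ccc(C)cc2)cc1OS(=O)(=O)c1ccc(C)cc1 | intermediate
24 | (2R,3R)-3-(3,5-dihydroxyphenyl)-5-[(2R,3R)-3-(3,5-dihydroxyphenyl)-4,6-bis(triflyloxy)-2,3-dihydrobenzofuran-2-yl]-2-[2,4-bis(tosyloxy)phenyl]-6-(tosyloxy)-2,3-dihydrobenzofuran | Oc1cc(O)cc(c1)[C@@H]1c2cc([C@@H]3Oc4cc(OS(=O)(=O)C(F)(F)F)cc(OS(=O)(=O)C(F)(F)F)c4[C@H]3c3cc(O)cc(O)c3)c(OS(=O)(=O)c3ccc(C)cc3)cc2O[C@H]1c1ccc(OS(=O)(=O)c2ccc(C)cc2)cc1OS(=O)(=O)c1ccc(C)cc1 | intermediate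
25 | 2,4-dihydroxybenzaldehyde | O=Cc1ccc(O)cc1O | starting material
26 | 2,4-bis(tosyloxy)benzaldehyde | O=Cc1ccc(OS(=O)(=O)c2ccc(C)cc2)cc1OS(=O)(=O)c1ccc(C)cc1 | intermediate
27 | 2,4-bis(tosyloxy)styrene | C=Cc1ccc(OS(=O)(=O)c2ccc(C)cc2)cc1OS(=O)(=O)c1ccc(C)cc1 | intermediate
28 | (2R,3R)-5-[(2R,3R)-6-[(E)-2-[2,4-bis(tosyloxy)phenyl]ethenyl]-3-(3,5-dihydroxyphenyl)-4-(triflyloxy)-2,3-dihydrobenzofuran-2-yl]-3-(3,5-dihydroxyphenyl)-2-[2,4-bis(tosyloxy)phenyl]-6-(tosyloxy)-2,3-dihydrobenzofuran | Oc1cc(O)cc(c1)[C@@H]1c2cc([C@@H]3Oc4cc(/C=C/c5ccc(OS(=O)(=O)c6ccc(C)cc6)cc5OS(=O)(=O)c5ccc(C)cc5)cc(OS(=O)(=O)C(F)(F)F)c4[C@H]3c3cc(O)cc(O)c3)c(OS(=O)(=O)c3ccc(C)cc3)cc2O[C@H]1c1ccc(OS(=O)(=O)c2ccc(C)cc2)cc1OS(=O)(=O)c1ccc(C)cc1 | intermediate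
29 | (2R,3R)-2-(2,4-dihydroxyphenyl)-3-(3,5-dihydroxyphenyl)-5-[(2R,3R)-6-[(E)-2-(2,4-dihydroxyphenyl)ethenyl]-3-(3,5-dihydroxyphenyl)-4-hydroxy-2,3-dihydrobenzofuran-2-yl]-2,3-dihydrobenzofuran-6-ol | Oc1cc(O)cc([C@@H]2c3cc([C@@H]4Oc5cc(/C=C/c6ccc(O)cc6O)cc(O)c5[C@H]4c4cc(O)cc(O)c4)c(O)cc3O[C@H]2c2ccc(O)cc2O)c1 | target

**Step count and risks**

Total step count: 21. Longest linear sequence: 15 steps (steps 1–3, 5, 7–9, 12–17, 20, 21).

Steps most likely to fail:

Step 14. The cation has only a moderately activated ring carbon to attack (ortho to a single ether oxygen). Loss of the C2 proton to an aryl enol ether may therefore outrun ring closure, as may acid-promoted opening of ring F followed by capture of its C2 cation by ring B. The fallback makes the C–C bond first and the C–O bond last, both stereospecifically. A Heck reaction of styrene 27 with bromide 8 (Pd(OAc)2, P(o-tol)3, Et3N, DMF) gives (E)-1-[3,5-bis(benzyloxy)phenyl]-2-[2,4-bis(tosyloxy)phenyl]ethene F3. Shi epoxidation (D-fructose-derived ketone, KHSO5, K2CO3 buffer, MeCN–water, 0 °C) gives (2R,3R)-2-[2,4-bis(tosyloxy)phenyl]-3-[3,5-bis(benzyloxy)phenyl]oxirane F4. Phenol 14 then opens F4 at the carbon next to ring B, with inversion, through its only unhindered ortho carbon C5 (Friedel–Crafts alkylation of a phenol by an aryl epoxide in (CF3)2CHOH). This gives (1S,2R)-2-[3,5-bis(benzyloxy)phenyl]-1-[2,4-bis(tosyloxy)phenyl]-2-{5-[(2R,3R)-4,6-bis(allyloxy)-3-[3,5-bis(benzyloxy)phenyl]-2,3-dihydrobenzofuran-2-yl]-2-hydroxy-4-(tosyloxy)phenyl}ethan-1-ol F5. Intramolecular Mitsunobu etherification (PPh3, DIAD, THF), with inversion at the carbinol, closes ring D trans and returns to 21.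

Step 5. The ortho-tosyloxy group of the diazo ester may erode enantioselectivity, or the allyl ethers may divert the palladium catalyst (isomerisation, cyclopropanation). Either would compromise the stereocentre on which step 8 relies. The fallback replaces carbene insertion by a stereospecific SN2 etherification. Diazo ester 4 is oxidised with dimethyldioxirane to methyl 2-oxo-2-[2-(tosyloxy)-4-(triflyloxy)phenyl]acetate F1. Asymmetric transfer hydrogenation (RuCl(p-cymene)[TsDPEN] of the enantiomeric series that gives the (R)-alcohol, HCO2H–Et3N) gives methyl (2R)-2-hydroxy-2-[2-(tosyloxy)-4-(triflyloxy)phenyl]acetate F2. A Mitsunobu reaction of F2 with phenol 6 (PPh3, DIAD, THF, 0 °C) inverts the centre and returns to 7. The same remedy would serve step 12.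

Step 20. Oxidative addition may not discriminate enough between the two aryl triflates (double coupling, or coupling at C4), or triflyl groups may transfer to the free phenols at 90 °C. The fallback moves site selection to the phenol stage. Diol 22 is mono-triflated at the unhindered C6 hydroxyl with PhNTf2 (1 equiv, K2CO3, THF) to give the C6 mono-triflate with free C4 hydroxyl F6. Hydrogenolysis (H2, Pd/C) gives the corresponding pentaphenol F7. A Heck reaction with 27 under the conditions of step 20 gives the stilbene with free C4 hydroxyl F8. The conditions of step 21 then lead to 29.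

**Further compounds**
F1 | step 5 | methyl 2-oxo-2-[2-(tosyloxy)-4-(triflyloxy)phenyl]acetate | COC(=O)C(=O)c1ccc(OS(=O)(=O)C(F)(F)F)cc1OS(=O)(=O)c1ccc(C)cc1
F2 | step 5 | methyl (2R)-2-hydroxy-2-[2-(tosyloxy)-4-(triflyloxy)phenyl]acetate | COC(=O)[C@H](O)c1ccc(OS(=O)(=O)C(F)(F)F)cc1OS(=O)(=O)c1ccc(C)cc1
F3 | step 14 | (E)-1-[3,5-bis(benzyloxy)phenyl]-2-[2,4-bis(tosyloxy)phenyl]ethene | Cc1ccc(cc1)S(=O)(=O)Oc1ccc(/C=C/c2cc(OCc3ccccc3)cc(OCc3ccccc3)c2)c(OS(=O)(=O)c2ccc(C)cc2)c1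
F4 | step 14 | (2R,3R)-2-[2,4-bis(tosyloxy)phenyl]-3-[3,5-bis(benzyloxy)phenyl]oxirane | c1c(OCc2ccccc2)cc(OCc2ccccc2)cc1[C@H]1O[C@@H]1c1ccc(OS(=O)(=O)c2ccc(C)cc2)cc1OS(=O)(=O)c1ccc(C)cc1
F5 | step 14 | (1S,2R)-2-[3,5-bis(benzyloxy)phenyl]-1-[2,4-bis(tosyloxy)phenyl]-2-{5-[(2R,3R)-4,6-bis(allyloxy)-3-[3,5-bis(benzyloxy)phenyl]-2,3-dihydrobenzofuran-2-yl]-2-hydroxy-4-(tosyloxy)phenyl}ethan-1-ol | c1ccccc1COc1cc(OCc2ccccc2)cc(c1)[C@H](c1cc([C@@H]2Oc3cc(OCC=C)cc(OCC=C)c3[C@H]2c2cc(OCc3ccccc3)cc(OCc3ccccc3)c2)c(OS(=O)(=O)c2ccc(C)cc2)cc1O)[C@H](O)c1ccc(OS(=O)(=O)c2ccc(C)cc2)cc1OS(=O)(=O)c1ccc(C)cc1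
F6 | step 20 | (2R,3R)-5-[(2R,3R)-3-[3,5-bis(benzyloxy)phenyl]-4-hydroxy-6-(triflyloxy)-2,3-dihydrobenzofuran-2-yl]-3-[3,5-bis(benzyloxy)phenyl]-2-[2,4-bis(tosyloxy)phenyl]-6-(tosyloxy)-2,3-dihydrobenzofuran | c1ccccc1COc1cc(OCc2ccccc2)cc(c1)[C@@H]1c2cc([C@@H]3Oc4cc(OS(=O)(=O)C(F)(F)F)cc(O)c4[C@H]3c3cc(OCc4ccccc4)cc(OCc4ccccc4)c3)c(OS(=O)(=O)c3ccc(C)cc3)cc2O[C@H]1c1ccc(OS(=O)(=O)c2ccc(C)cc2)cc1OS(=O)(=O)c1ccc(C)cc1
F7 | step 20 | (2R,3R)-3-(3,5-dihydroxyphenyl)-5-[(2R,3R)-3-(3,5-dihydroxyphenyl)-4-hydroxy-6-(triflyloxy)-2,3-dihydrobenzofuran-2-yl]-2-[2,4-bis(tosyloxy)phenyl]-6-(tosyloxy)-2,3-dihydrobenzofuran | Oc1cc(O)cc(c1)[C@@H]1c2cc([C@@H]3Oc4cc(OS(=O)(=O)C(F)(F)F)cc(O)c4[C@H]3c3cc(O)cc(O)c3)c(OS(=O)(=O)c3ccc(C)cc3)cc2O[C@H]1c1ccc(OS(=O)(=O)c2ccc(C)cc2)cc1OS(=O)(=O)c1ccc(C)cc1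
F8 | step 20 | (2R,3R)-5-[(2R,3R)-6-[(E)-2-[2,4-bis(tosyloxy)phenyl]ethenyl]-3-(3,5-dihydroxyphenyl)-4-hydroxy-2,3-dihydrobenzofuran-2-yl]-3-(3,5-dihydroxyphenyl)-2-[2,4-bis(tosyloxy)phenyl]-6-(tosyloxy)-2,3-dihydrobenzofuran | Oc1cc(O)cc(c1)[C@@H]1c2cc([C@@H]3Oc4cc(/C=C/c5ccc(OS(=O)(=O)c6ccc(C)cc6)cc5OS(=O)(=O)c5ccc(C)cc5)cc(O)c4[C@H]3c3cc(O)cc(O)c3)c(OS(=O)(=O)c3ccc(C)cc3)cc2O[C@H]1c1ccc(OS(=O)(=O)c2ccc(C)cc2)cc1OS(=O)(=O)c1ccc(C)cc1
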